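**Retrosynthetic overview**

1. Prostanoid numbering is used: ring A is the cyclopentenone C8–C12 and ring B is the lactone (O, C1–C4). The last C–C disconnection is C6–C7, a stereoretentive Suzuki union of a ring A (Z)-enol triflate (source of 7Z) with a ring B (E)-alkenylboronate (source of 5E). The C12 acetate is put on last.
2. Enabling feature: in ring B the bond from the ring oxygen to C4 is a secondary allylic ester bond, because C4 carries the C5=C6 alkene. C4–C5–C6 is therefore an allyl unit, and ring B with a C5=C6 vinyl group is an isomer of achiral, acyclic hex-5-ynoic acid (C5≡C6).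
3. Key disconnection O–C4: a rhodium hydride cycloisomerisation (alkyne → allene → π-allyl → C–O reductive elimination) makes ring B, C4 (R) and the C5=C6 alkene in one reagent-free operation. It precedes the union because any C4 cation equivalent on the full C4–C9 trienone would delocalise to C8 and erase 7Z.
4. Ring A is bought as (S)-4-silyloxycyclopentenone. Its C9 stereocentre steers the C12–C13 bond formation and is then oxidised to the C9 ketone. C7 enters by formylation at C8.
5. Order of rings: ring A (purchased), ring B (key step), then union of the two.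

Key step: step 8

In step 8, the antipode of DIOP that delivers (R) at C4 is meant.

Step 1
Reactants: 1 (2Z)-oct-2-en-1-ol
Product: 2 (2Z)-1-chlorooct-2-ene
Conditions: PPh3, Cl3CC(O)CCl3, CH2Cl2, 0 °C
Reagents that add atoms: hexachloroacetone, ClC(Cl)(Cl)C(=O)C(Cl)(Cl)Cl
Why: Appel-type chlorination runs by SN2 displacement on the alkoxyphosphonium salt under neutral conditions, so neither allylic transposition nor Z-to-E isomerisation is expected.

Step 2
Reactants: 2 (2Z)-1-chlorooct-2-ene; 3 (4S)-4-[(tert-butyldimethylsilyl)oxy]cyclopent-2-en-1-one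
Product: 5 (1R,4S)-4-[(tert-butyldimethylsilyl)oxy]-1-[(2Z)-oct-2-en-1-yl]cyclopent-2-en-1-ol (OH and OTBS cis), via octenylbarium chloride 4 (not isolated)
Conditions: activated Ba (from BaI2, Li, biphenyl, THF, rt), 2, THF, −78 °C; then 3, −78 °C; aq NH4Cl
Reagents that add atoms: none
Why: Allylbarium reagents undergo 1,2-addition to carbonyl groups at their α-carbon with retention of the Z geometry (α-selective allylmetal addition), and approach anti to the C9 silyloxy group should set C12 with OH cis to OTBS, the minor epimer being removed by chromatography.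

Step 3
Reactants: 5 (1R,4S)-4-[(tert-butyldimethylsilyl)oxy]-1-[(2Z)-oct-2-en-1-yl]cyclopent-2-en-1-ol
Product: 6 (1R,4S)-1-[(2Z)-oct-2-en-1-yl]cyclopent-2-ene-1,4-diol (cis-diol)
Conditions: Bu4NF, THF, 0 °C to rt
Reagents that add atoms: none
Why: Fluoride-mediated desilylation removes the only silyl ether under non-acidic conditions that cannot ionise the tertiary allylic alcohol.

Step 4
Reactants: 6 (1R,4S)-1-[(2Z)-oct-2-en-1-yl]cyclopent-2-ene-1,4-diol
Product: 7 (4R)-4-hydroxy-4-[(2Z)-oct-2-en-1-yl]cyclopent-2-en-1-one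
Conditions: MnO2, CH2Cl2, rt
Reagents that add atoms: none
Why: Allylic oxidation with MnO2 touches only the secondary allylic carbinol C9, so the relay stereocentre is erased and C12 remains as the only stereocentre of ring A.

Step 5
Reactants: 7 (4R)-4-hydroxy-4-[(2Z)-oct-2-en-1-yl]cyclopent-2-en-1-one
Product: 8 (4R)-4-[(2Z)-oct-2-en-1-yl]-4-[(triethylsilyl)oxy]cyclopent-2-en-1-one
Conditions: Et3SiOTf, 2,6-lutidine, CH2Cl2, −78 to 0 °C
Reagents that add atoms: triethylsilyl trifluoromethanesulfonate, CC[Si](CC)(CC)OS(=O)(=O)C(F)(F)F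
Why: A silyl triflate with a hindered pyridine base silylates even a tertiary alcohol and turns C12–O into a poor leaving group for the enolate chemistry that follows.

Step 6
Reactants: 8 (4R)-4-[(2Z)-oct-2-en-1-yl]-4-[(triethylsilyl)oxy]cyclopent-2-en-1-one
Product: 10 (4S,5Z)-5-(hydroxymethylidene)-4-[(2Z)-oct-2-en-1-yl]-4-[(triethylsilyl)oxy]cyclopent-2-en-1-one, via lithium enolate 9 (not isolated)
Conditions: LiN(iPr)2, THF, −78 °C; HCO2CH2CF3, −78 °C; aq NH4Cl
Reagents that add atoms: 2,2,2-trifluoroethyl formate, O=COCC(F)(F)F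
Why: Kinetic deprotonation at C8 gives the cross-conjugated enolate, and Claisen-type C-formylation with the activated formate gives the β-ketoaldehyde, which should rest as the hydrogen-bonded (Z)-hydroxymethylidene tautomer.

Step 7
Reactants: 10 (4S,5Z)-5-(hydroxymethylidene)-4-[(2Z)-oct-2-en-1-yl]-4-[(triethylsilyl)oxy]cyclopent-2-en-1-one
Product: 11 (Z)-{(5S)-5-[(2Z)-oct-2-en-1-yl]-2-oxo-5-[(triethylsilyl)oxy]cyclopent-3-en-1-ylidene}methyl trifluoromethanesulfonate
Conditions: Tf2O, LiOTf, iPr2NEt, CH2Cl2, −78 to −20 °C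
Reagents that add atoms: trifluoromethanesulfonic anhydride, O=S(=O)(OS(=O)(=O)C(F)(F)F)C(F)(F)F
Why: In this chelation-controlled enol triflate formation the lithium-bridged U-shaped enolate of the 1,3-dicarbonyl unit is trapped at the less hindered exocyclic oxygen, so OTf stays cis to C9=O, which is the 7Z geometry of the target.

Step 8
Reactants: 12 hex-5-ynoic acid
Product: 14 (5R)-5-ethenyloxolan-2-one, via allenic acid 13 (not isolated)
Conditions: [Rh(cod)Cl]2 (2.5 mol %), DIOP (5 mol %; ligand enantiomer chosen for (R) at C4), ClCH2CH2Cl (0.05 M), 70 °C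
Reagents that add atoms: none
Why: Oxidative addition of the carboxylic O–H of 12 to monovalent rhodium gives a trivalent rhodium hydride carboxylate, which hydrometalates the C5≡C6 alkyne and β-hydride-eliminates across C4–H to the allene 13; re-addition of Rh–H to the central allene carbon C5 gives a π-allyl over C4–C5–C6 that still carries its own carboxylate, and C–O reductive elimination at the substituted terminus C4 forms the O–C4 bond. The closest known reaction type is the rhodium/bisphosphine-catalysed redox-neutral addition of carboxylic acids to terminal alkynes and allenes, which gives branched allylic esters, has been run intramolecularly to lactones and macrolactones, and has been run enantioselectively with DIOP-type ligands. Ring B closes in a 5-exo mode, with O, C1, C2, C3 and C4 in the ring and C5=C6 left exocyclic as the vinyl group. The only new stereocentre, C4, is controlled by the chiral bisphosphine, because the two π-allyl diastereomers interconvert by π–σ–π slippage through the unsubstituted terminus C6 and the faster reductive elimination is expected to give (R). The step needs C–O bond formation at C4 rather than C6, secured by the intrinsic branched preference of rhodium and by five- versus seven-membered ring closure, and it needs the hydride pathway rather than direct 6-exo-dig addition of the acid to the alkyne, secured by a neutral, electron-rich catalyst that is not π-acidic, while dilution suppresses intermolecular esterification. In one isomerisation without reagent or by-product an achiral, acyclic, purchasable acid becomes ring B with C4, the O–C4 bond and the future C5=C6 alkene in place.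

Step 9
Reactants: 14 (5R)-5-ethenyloxolan-2-one; 15 2-ethenyl-4,4,5,5-tetramethyl-1,3,2-dioxaborolane
Product: 16 (5R)-5-[(E)-2-(4,4,5,5-tetramethyl-1,3,2-dioxaborolan-2-yl)ethenyl]oxolan-2-one
Conditions: second-generation Hoveyda–Grubbs catalyst (5 mol %), CH2Cl2, 40 °C
Reagents that add atoms: none
Why: Olefin cross-metathesis of a terminal alkene with vinyl-Bpin is E-selective for steric reasons and leaves the allylic stereocentre C4 untouched.

Step 10
Reactants: 11 (Z)-enol triflate of ring A; 16 (E)-alkenylboronate of ring B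
Product: 17 (5R)-5-[(1E,3Z)-3-{(5S)-5-[(2Z)-oct-2-en-1-yl]-2-oxo-5-[(triethylsilyl)oxy]cyclopent-3-en-1-ylidene}prop-1-en-1-yl]oxolan-2-one
Conditions: PdCl2(dppf) (5 mol %), K3PO4, THF–H2O, rt
Reagents that add atoms: none
Why: Suzuki–Miyaura coupling retains the geometry of both alkenyl partners, so 7Z comes from 11 and 5E from 16, and the fast oxidative addition of the electron-poor enol triflate to zerovalent palladium at room temperature should outrun ionisation of the allylic lactone.

Step 11
Reactants: 17 triethylsilyl-protected dienone lactone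
Product: 18 (5R)-5-[(1E,3Z)-3-{(5S)-5-hydroxy-5-[(2Z)-oct-2-en-1-yl]-2-oxocyclopent-3-en-1-ylidene}prop-1-en-1-yl]oxolan-2-one
Conditions: HF·pyridine, THF, 0 °C
Reagents that add atoms: none
Why: Fluoride-driven desilylation under mildly acidic, non-nucleophilic conditions frees the tertiary alcohol without touching the lactone or isomerising the cross-conjugated dienone.

Step 12
Reactants: 18 tertiary alcohol
Product: 19 target clavulolactone, (5R)-5-[(1E,3Z)-3-{(5S)-5-acetoxy-5-[(2Z)-oct-2-en-1-yl]-2-oxocyclopent-3-en-1-ylidene}prop-1-en-1-yl]oxolan-2-one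
Conditions: Ac2O, Et3N, DMAP (cat.), CH2Cl2, 0 °C to rt
Reagents that add atoms: acetic anhydride, CC(=O)OC(C)=O
Why: DMAP-catalysed acylation is the standard way to esterify a hindered tertiary alcohol, ionisation at C12 is disfavoured by the adjacent electron-poor dienone, and the step completes the target with all stereocentres and alkene geometries unchanged.

**Compound list**

1 | (2Z)-oct-2-en-1-ol | CCCCC/C=C\CO | starting material
2 | (2Z)-1-chlorooct-2-ene | CCCCC/C=C\CCl | intermediate
3 | (4S)-4-[(tert-butyldimethylsilyl)oxy]cyclopent-2-en-1-one | O=C1C=C[C@@H](O[Si](C)(C)C(C)(C)C)C1 | starting material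
4 | [(2Z)-oct-2-en-1-yl]barium chloride | CCCCC/C=C\C[Ba]Cl | intermediate
5 | (1R,4S)-4-[(tert-butyldimethylsilyl)oxy]-1-[(2Z)-oct-2-en-1-yl]cyclopent-2-en-1-ol | CCCCC/C=C\C[C@]1(O)C=C[C@@H](O[Si](C)(C)C(C)(C)C)C1 | intermediate
6 | (1R,4S)-1-[(2Z)-oct-2-en-1-yl]cyclopent-2-ene-1,4-diol | CCCCC/C=C\C[C@]1(O)C=C[C@@H](O)C1 | intermediate
7 | (4R)-4-hydroxy-4-[(2Z)-oct-2-en-1-yl]cyclopent-2-en-1-one | CCCCC/C=C\C[C@]1(O)C=CC(=O)C1 | intermediate
8 | (4R)-4-[(2Z)-oct-2-en-1-yl]-4-[(triethylsilyl)oxy]cyclopent-2-en-1-one | CCCCC/C=C\C[C@]1(O[Si](CC)(CC)CC)C=CC(=O)C1 | intermediate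
9 | lithium cross-conjugated enolate of 8 (C8=C9–OLi) | CCCCC/C=C\C[C@]1(O[Si](CC)(CC)CC)C=CC([O-])=C1.[Li+] | intermediate
10 | (4S,5Z)-5-(hydroxymethylidene)-4-[(2Z)-oct-2-en-1-yl]-4-[(triethylsilyl)oxy]cyclopent-2-en-1-one | CCCCC/C=C\C[C@]1(O[Si](CC)(CC)CC)C=CC(=O)/C1=C\O | intermediate
11 | (Z)-{(5S)-5-[(2Z)-oct-2-en-1-yl]-2-oxo-5-[(triethylsilyl)oxy]cyclopent-3-en-1-ylidene}methyl trifluoromethanesulfonate | CCCCC/C=C\C[C@]1(O[Si](CC)(CC)CC)C=CC(=O)/C1=C\OS(=O)(=O)C(F)(F)F | intermediate
12 | hex-5-ynoic acid | C#CCCCC(=O)O | starting material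
13 | hexa-4,5-dienoic acid | C=C=CCCC(=O)O | intermediate
14 | (5R)-5-ethenyloxolan-2-one | C=C[C@H]1CCC(=O)O1 | intermediate
15 | 2-ethenyl-4,4,5,5-tetramethyl-1,3,2-dioxaborolane | C=CB1OC(C)(C)C(C)(C)O1 | starting material
16 | (5R)-5-[(E)-2-(4,4,5,5-tetramethyl-1,3,2-dioxaborolan-2-yl)ethenyl]oxolan-2-one | CC1(C)OB(/C=C/[C@H]2CCC(=O)O2)OC1(C)C | intermediate
17 | (5R)-5-[(1E,3Z)-3-{(5S)-5-[(2Z)-oct-2-en-1-yl]-2-oxo-5-[(triethylsilyl)oxy]cyclopent-3-en-1-ylidene}prop-1-en-1-yl]oxolan-2-one | CCCCC/C=C\C[C@]1(O[Si](CC)(CC)CC)C=CC(=O)/C1=C\C=C\[C@H]1CCC(=O)O1 | intermediate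
18 | (5R)-5-[(1E,3Z)-3-{(5S)-5-hydroxy-5-[(2Z)-oct-2-en-1-yl]-2-oxocyclopent-3-en-1-ylidene}prop-1-en-1-yl]oxolan-2-one | CCCCC/C=C\C[C@]1(O)C=CC(=O)/C1=C\C=C\[C@H]1CCC(=O)O1 | intermediate
19 | target clavulolactone, (5R)-5-[(1E,3Z)-3-{(5S)-5-acetoxy-5-[(2Z)-oct-2-en-1-yl]-2-oxocyclopent-3-en-1-ylidene}prop-1-en-1-yl]oxolan-2-one | CCCCC/C=C\C[C@]1(OC(C)=O)C=CC(=O)/C1=C\C=C\[C@H]1CCC(=O)O1 | target

Total step count: 12.
Longest linear sequence: 10 steps (1 → 2 → 5 → 6 → 7 → 8 → 10 → 11 → 17 → 18 → 19).

**Steps most likely to fail**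

**Step 8.**
- Risk: direct exo-dig addition of the acid to the alkyne may outrun the hydride pathway. Ligand control over the small-ring reductive elimination may also be too weak and erode the enantiomeric purity at C4.
- Fallback: it sets out from 12 and comes back at 14. Base-mediated migration of the triple bond (KOtBu, DMSO) should give hex-4-ynoic acid F1. Semihydrogenation over Pd/CaCO3 poisoned with Pb(OAc)2 and quinoline should give (4Z)-hex-4-enoic acid F2. Asymmetric selenolactonisation with 2-(1-hydroxypropyl)phenylselenenyl triflate at −78 °C or below again closes O–C4, by anti 5-exo opening of the seleniranium ion, and should give the selenolactone F3. Because the selenium group is chiral, F3 can be freed from its diastereomer by chromatography, and the reagent is used as the enantiomer that gives (R) at C4. Oxidation with H2O2 to the selenoxide F4 and its syn elimination away from the oxygen-bearing carbon should give 14.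

**Step 7.**
- Risk: the Z geometry may erode through reversible addition of amine or triflate to the β-carbon of the enol triflate, or sulfonylation may take place at the ring carbonyl oxygen.
- Fallback: it sets out from 8 (with 14 as the source of C5–C7) and comes back at 17. Cross-metathesis of 14 with crotonaldehyde (second-generation Hoveyda–Grubbs catalyst) should give (2E)-3-[(2R)-5-oxooxolan-2-yl]prop-2-enal F5. Aldol addition of enolate 9, made from 8 with LiN(iPr)2 at −78 °C, to F5 should give the aldol F6 as a mixture at C7 and C8. Mesylation (MsCl, Et3N) to the mesylate F7 and E1cB elimination with DBU should give 17 together with its 7E isomer F8. The two are separated by chromatography, and F8 is re-equilibrated by irradiation and recycled.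

**Step 2.**
- Risk: the allylmetal may isomerise with loss of α-selectivity or of the Z geometry, the enone may be enolised with loss of the silyloxy group, or facial selectivity may be poor.
- Fallback: it sets out from 3 and comes back at 5. CeCl3-promoted 1,2-addition of allylMgBr, which has no regiochemical ambiguity, should give (1R,4S)-4-[(tert-butyldimethylsilyl)oxy]-1-(prop-2-en-1-yl)cyclopent-2-en-1-ol F9. Z-selective cross-metathesis of F9 with hept-1-ene, using the cyclometalated Z-selective Grubbs ruthenium catalyst, should give 5.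

**Further compounds**

F1 | step 8 | hex-4-ynoic acid | CC#CCCC(=O)O
F2 | step 8 | (4Z)-hex-4-enoic acid | C/C=C\CCC(=O)O
F3 | step 8 | (5R)-5-[(1R)-1-{[2-(1-hydroxypropyl)phenyl]selanyl}ethyl]oxolan-2-one (hydroxypropyl stereocentre left unspecified in the SMILES of F3 and F4) | C[C@@H]([Se]c1ccccc1C(O)CC)[C@H]1CCC(=O)O1
F4 | step 8 | selenoxide of F3 | C[C@@H]([Se](=O)c1ccccc1C(O)CC)[C@H]1CCC(=O)O1
F5 | step 7 | (2E)-3-[(2R)-5-oxooxolan-2-yl]prop-2-enal | O=C/C=C/[C@H]1CCC(=O)O1
F6 | step 7 | C7 aldol of 8 with F5 (mixture at C7 and C8) | CCCCC/C=C\C[C@]1(O[Si](CC)(CC)CC)C=CC(=O)C1C(O)/C=C/[C@H]1CCC(=O)O1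
F7 | step 7 | C7 mesylate of F6 | CCCCC/C=C\C[C@]1(O[Si](CC)(CC)CC)C=CC(=O)C1C(OS(C)(=O)=O)/C=C/[C@H]1CCC(=O)O1
F8 | step 7 | 7E isomer of 17 | CCCCC/C=C\C[C@]1(O[Si](CC)(CC)CC)C=CC(=O)/C1=C/C=C/[C@H]1CCC(=O)O1
F9 | step 2 | (1R,4S)-4-[(tert-butyldimethylsilyl)oxy]-1-(prop-2-en-1-yl)cyclopent-2-en-1-ol | C=CC[C@]1(O)C=C[C@@H](O[Si](C)(C)C(C)(C)C)C1
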